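**Retrosynthetic overview**

1. The strategy rests on the 2,4,6-trihydroxyphenyl ketone. Its six ring carbons carry oxygen in a 1,3,5 pattern and the acyl carbon C1 sits on the ring carbon flanked by two of them, which is the folded form of a linear 3,5,7-trioxo ester. The arene is therefore closed from an open chain and not made by Friedel-Crafts acylation, which the skipped tetraene would not tolerate.
2. The trioxo ester is cut between C6 and C7 into the trianion of methyl 3,5-dioxohexanoate (from dehydroacetic acid) and the C20 methyl ester.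
3. The all-Z tetraene comes from a skipped tetrayne by syn semihydrogenation. The tetrayne comes from a C1-C10 bromodiyne and a C11-C20 diyne, each built by copper-mediated alkyne propargylation.
4. C17 is bought as (R)-2-propyloxirane and opened at its CH2 carbon.
5. Ring order: the benzene ring is the only ring and is closed last but one, before desilylation.

Key step: step 12

Assumption: Mg(OMe)2 and LiN(iPr)2 are used as commercial solutions, and the trioxo ester 19 is drawn as its keto tautomer although it will exist largely as enols.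

**Route**

Step 1
Reactants: 1 (R)-2-propyloxirane; 2 ethynyltrimethylsilane
Product: 4 (R)-1-(trimethylsilyl)hept-1-yn-4-ol, via lithium (trimethylsilyl)acetylide 3 (not isolated)
Conditions: 2, n-BuLi, THF, −78 °C; BF3·OEt2, then 1, −78 °C; H2O
Reagents that add atoms: none
Why: BF3-assisted SN2 opening of the terminal epoxide by the lithium acetylide (Yamaguchi–Hirao alkynylation) occurs at the unsubstituted CH2, so no bond to the carbinol carbon is touched and the R configuration of 1 is carried over.

Step 2
Reactants: 4 (R)-1-(trimethylsilyl)hept-1-yn-4-ol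
Product: 5 (R)-4-(tert-butyldimethylsilyloxy)-1-(trimethylsilyl)hept-1-yne
Conditions: TBSCl, imidazole, DMF, rt
Reagents that add atoms: tert-butyldimethylsilyl chloride, CC(C)(C)[Si](C)(C)Cl
Why: Standard O-silylation of a secondary alcohol, giving an ether that should withstand carbonate, LiN(iPr)2 and Mg(OMe)2 later on.

Step 3
Reactants: 5 (R)-4-(tert-butyldimethylsilyloxy)-1-(trimethylsilyl)hept-1-yne
Product: 6 (R)-4-(tert-butyldimethylsilyloxy)hept-1-yne
Conditions: K2CO3 (cat.), MeOH, rt
Reagents that add atoms: none
Why: Base-catalysed methanolysis of the alkynyl C–Si bond (protodesilylation) is far faster than cleavage of the O–Si bond of the hindered silyl ether, and the isolated alkyne cannot isomerise.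

Step 4
Reactants: 6 (R)-4-(tert-butyldimethylsilyloxy)hept-1-yne; 7 3-bromo-1-(trimethylsilyl)prop-1-yne
Product: 8 (R)-7-(tert-butyldimethylsilyloxy)-1-(trimethylsilyl)deca-1,4-diyne
Conditions: CuI, NaI, Cs2CO3, DMF, rt
Reagents that add atoms: none
Why: Copper-mediated coupling of the copper acetylide with the propargylic halide (activated by Finkelstein exchange) should give the 1,4-diyne by direct substitution, and the silyl cap stops the product from coupling again.

Step 5
Reactants: 8 (R)-7-(tert-butyldimethylsilyloxy)-1-(trimethylsilyl)deca-1,4-diyne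
Product: 9 (R)-7-(tert-butyldimethylsilyloxy)deca-1,4-diyne
Conditions: AgNO3 (cat.), MeOH/H2O/CH2Cl2, rt
Reagents that add atoms: none
Why: Silver-catalysed protodesilylation of the alkynyl silane runs without base, which should spare the skipped diyne from propargyl–allenyl isomerisation and leave the silyl ether in place.

Step 6
Reactants: 10 methyl hex-5-ynoate; 11 4-chlorobut-2-yn-1-ol
Product: 12 methyl 10-hydroxydeca-5,8-diynoate
Conditions: CuI, NaI, Cs2CO3, DMF, rt
Reagents that add atoms: none
Why: The same copper-mediated alkyne propargylation, which tolerates the free primary alcohol and the methyl ester.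

Step 7
Reactants: 12 methyl 10-hydroxydeca-5,8-diynoate
Product: 13 methyl 10-bromodeca-5,8-diynoate
Conditions: CBr4, PPh3, CH2Cl2, −20 to 0 °C
Reagents that add atoms: carbon tetrabromide, BrC(Br)(Br)Br
Why: Appel reaction converts the primary propargylic alcohol into the bromide under neutral conditions that should not disturb the skipped diyne.

Step 8
Reactants: 9 (R)-7-(tert-butyldimethylsilyloxy)deca-1,4-diyne; 13 methyl 10-bromodeca-5,8-diynoate
Product: 14 methyl (R)-17-(tert-butyldimethylsilyloxy)icosa-5,8,11,14-tetraynoate
Conditions: CuI, NaI, Cs2CO3, DMF, rt, argon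
Reagents that add atoms: none
Why: Copper-mediated coupling of the terminal diyne with the propargylic bromide forms the C10–C11 bond and completes the C20 skipped tetrayne, which should be handled under argon and reduced at once.

Step 9
Reactants: 14 methyl (R)-17-(tert-butyldimethylsilyloxy)icosa-5,8,11,14-tetraynoate
Product: 15 methyl (5Z,8Z,11Z,14Z,17R)-17-(tert-butyldimethylsilyloxy)icosa-5,8,11,14-tetraenoate
Conditions: H2 (1 atm), Ni2B catalyst (from Ni(OAc)2·4H2O and NaBH4), ethylenediamine, EtOH, rt
Reagents that add atoms: none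
Why: Catalytic semihydrogenation on the amine-moderated nickel boride surface delivers both hydrogens to one face of each alkyne, so each of the four alkynes should become a Z alkene while ester and silyl ether stay untouched.

Step 10
Reactants: 16 dehydroacetic acid
Product: 17 methyl 3,5-dioxohexanoate
Conditions: Mg(OMe)2, MeOH, reflux; aq. HCl
Reagents that add atoms: magnesium methoxide, C[O-].C[O-].[Mg+2]; methanol, CO
Why: Methoxide opens the pyranone lactone and a retro-Claisen cleavage of the resulting triacylmethane expels the acetyl group as methyl acetate, the magnesium chelate shielding the 3,5-dioxo ester from further cleavage.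

Step 11
Reactants: 15 methyl (5Z,8Z,11Z,14Z,17R)-17-(tert-butyldimethylsilyloxy)icosa-5,8,11,14-tetraenoate; 17 methyl 3,5-dioxohexanoate
Product: 19 methyl (11Z,14Z,17Z,20Z,23R)-23-(tert-butyldimethylsilyloxy)-3,5,7-trioxohexacosa-11,14,17,20-tetraenoate, via trilithium trianion of methyl 3,5-dioxohexanoate 18 (not isolated)
Conditions: 17 (3 equiv), LiN(iPr)2 (3.0 equiv per 17), THF, −78 to 0 °C; 15, −78 to 0 °C; AcOH, −78 °C
Reagents that add atoms: none
Why: Claisen-type C-acylation of a polyanion, in which the last-formed and most nucleophilic terminal carbanion (C6) attacks the ester, three equivalents of trianion being used because the more acidic product consumes one, and no free amide base being left to touch the bis-allylic CH2 groups.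

Step 12
Reactants: 19 methyl (11Z,14Z,17Z,20Z,23R)-23-(tert-butyldimethylsilyloxy)-3,5,7-trioxohexacosa-11,14,17,20-tetraenoate
Product: 21 (5Z,8Z,11Z,14Z,17R)-17-(tert-butyldimethylsilyloxy)-1-(2,4,6-trihydroxyphenyl)icosa-5,8,11,14-tetraen-1-one, via 2-acylcyclohexane-1,3,5-trione tautomer 20 (not isolated)
Conditions: Mg(OMe)2 (5 equiv), MeOH/THF, rt to 45 °C, argon; cold 0.5 M HCl to pH 4
Reagents that add atoms: none
Why: Mg(OMe)2 turns the three ketones of 19 into a magnesium-chelated polyenolate, so the methyl ester carbon C1 is the only electrophilic carbonyl left, and the C6 carbanion between the C5 and C7 ketones adds to it with loss of methoxide. The closest known reaction type is the intramolecular Claisen (Dieckmann-type) condensation of 3,5,7-trioxoalkanoates to acylphloroglucinols, as in biomimetic polyketide cyclisations. The C1–C6 bond closes the six-membered carbocycle in a 6-exo-trig acyl substitution, and enolisation of trione 20 to the aromatic triol 21 is irreversible and drives the closure. No stereocentre is formed, and the silyloxy carbon is remote and untouched. The step needs Claisen closure in preference to aldol closure (C2 onto the C7 ketone, which leads to a resorcylate) and to O-acylation to a pyranone; anhydrous magnesium methoxide secures this by masking the ketones as chelated enolates and keeping the ester unhydrolysed. The base is mild enough that the bis-allylic CH2 groups and the silyl ether should survive.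

Step 13
Reactants: 21 (5Z,8Z,11Z,14Z,17R)-17-(tert-butyldimethylsilyloxy)-1-(2,4,6-trihydroxyphenyl)icosa-5,8,11,14-tetraen-1-one
Product: 22 (5Z,8Z,11Z,14Z,17R)-17-hydroxy-1-(2,4,6-trihydroxyphenyl)icosa-5,8,11,14-tetraen-1-one (target)
Conditions: HF·pyridine, THF/pyridine, 0 °C to rt, argon
Reagents that add atoms: none
Why: Buffered fluoride desilylation cleaves the O–Si bond without deprotonating the phenols or isomerising the skipped tetraene, and the C17–O bond is not touched, so the R configuration remains.

**Compound list**

1 | (R)-2-propyloxirane | CCC[C@@H]1CO1 | starting material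
2 | ethynyltrimethylsilane | C[Si](C)(C)C#C | starting material
3 | lithium (trimethylsilyl)acetylide | [Li]C#C[Si](C)(C)C | intermediate (not isolated)
4 | (R)-1-(trimethylsilyl)hept-1-yn-4-ol | CCC[C@@H](O)CC#C[Si](C)(C)C | intermediate
5 | (R)-4-(tert-butyldimethylsilyloxy)-1-(trimethylsilyl)hept-1-yne | CCC[C@@H](O[Si](C)(C)C(C)(C)C)CC#C[Si](C)(C)C | intermediate
6 | (R)-4-(tert-butyldimethylsilyloxy)hept-1-yne | CCC[C@@H](O[Si](C)(C)C(C)(C)C)CC#C | intermediate
7 | 3-bromo-1-(trimethylsilyl)prop-1-yne | C[Si](C)(C)C#CCBr | starting material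
8 | (R)-7-(tert-butyldimethylsilyloxy)-1-(trimethylsilyl)deca-1,4-diyne | CCC[C@@H](O[Si](C)(C)C(C)(C)C)CC#CCC#C[Si](C)(C)C | intermediate
9 | (R)-7-(tert-butyldimethylsilyloxy)deca-1,4-diyne | CCC[C@@H](O[Si](C)(C)C(C)(C)C)CC#CCC#C | intermediate
10 | methyl hex-5-ynoate | COC(=O)CCCC#C | starting material
11 | 4-chlorobut-2-yn-1-ol | OCC#CCCl | starting material
12 | methyl 10-hydroxydeca-5,8-diynoate | COC(=O)CCCC#CCC#CCO | intermediate
13 | methyl 10-bromodeca-5,8-diynoate | COC(=O)CCCC#CCC#CCBr | intermediate
14 | methyl (R)-17-(tert-butyldimethylsilyloxy)icosa-5,8,11,14-tetraynoate | CCC[C@@H](O[Si](C)(C)C(C)(C)C)CC#CCC#CCC#CCC#CCCCC(=O)OC | intermediate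
15 | methyl (5Z,8Z,11Z,14Z,17R)-17-(tert-butyldimethylsilyloxy)icosa-5,8,11,14-tetraenoate | CCC[C@@H](O[Si](C)(C)C(C)(C)C)C/C=C\C/C=C\C/C=C\C/C=C\CCCC(=O)OC | intermediate
16 | dehydroacetic acid (3-acetyl-6-methyl-2H-pyran-2,4(3H)-dione) | CC(=O)C1C(=O)C=C(C)OC1=O | starting material
17 | methyl 3,5-dioxohexanoate | COC(=O)CC(=O)CC(C)=O | intermediate
18 | trilithium trianion of methyl 3,5-dioxohexanoate | [Li+].[Li+].[Li+].COC(=O)C=C([O-])C=C([O-])[CH2-] | intermediate (not isolated)
19 | methyl (11Z,14Z,17Z,20Z,23R)-23-(tert-butyldimethylsilyloxy)-3,5,7-trioxohexacosa-11,14,17,20-tetraenoate | CCC[C@@H](O[Si](C)(C)C(C)(C)C)C/C=C\C/C=C\C/C=C\C/C=C\CCCC(=O)CC(=O)CC(=O)CC(=O)OC | intermediate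
20 | 2-[(5Z,8Z,11Z,14Z,17R)-17-(tert-butyldimethylsilyloxy)icosa-5,8,11,14-tetraenoyl]cyclohexane-1,3,5-trione | CCC[C@@H](O[Si](C)(C)C(C)(C)C)C/C=C\C/C=C\C/C=C\C/C=C\CCCC(=O)C1C(=O)CC(=O)CC1=O | intermediate (not isolated)
21 | (5Z,8Z,11Z,14Z,17R)-17-(tert-butyldimethylsilyloxy)-1-(2,4,6-trihydroxyphenyl)icosa-5,8,11,14-tetraen-1-one | CCC[C@@H](O[Si](C)(C)C(C)(C)C)C/C=C\C/C=C\C/C=C\C/C=C\CCCC(=O)c1c(O)cc(O)cc1O | intermediate
22 | (5Z,8Z,11Z,14Z,17R)-17-hydroxy-1-(2,4,6-trihydroxyphenyl)icosa-5,8,11,14-tetraen-1-one | CCC[C@@H](O)C/C=C\C/C=C\C/C=C\C/C=C\CCCC(=O)c1c(O)cc(O)cc1O | target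

**Step count**

Total: 13 steps. Longest linear sequence: 10 steps (steps 1, 2, 3, 4, 5, 8, 9, 11, 12, 13, from 1 to 22).

**Steps most likely to fail**

Step 11 (trianion acylation). The trianion may remove an α-proton from the ester in place of adding to its carbonyl, and the more acidic product quenches further trianion, so conversion may stall and 15 be returned. Fallback, setting out from 15: the ester would be treated with MeNH(OMe)·HCl and iPrMgCl in THF at −20 °C to give (5Z,8Z,11Z,14Z,17R)-17-(tert-butyldimethylsilyloxy)-N-methoxy-N-methylicosa-5,8,11,14-tetraenamide F1. F1 would then be added to trianion 18 (1.5 equiv) at −78 °C. With this acyl donor the adduct does not release the ketone before the acidic quench, so proton transfer from product to nucleophile is avoided. The sequence comes back to the route at 19.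

Step 12 (Claisen ring closure). The chain may close by the aldol path or by O-acylation, or be cut by retro-Claisen attack of methoxide, so that the acylphloroglucinol is not the main outcome. Fallback, setting out from 15 and using known aryllithium chemistry: phloroglucinol would be converted with chloromethyl methyl ether and iPr2NEt into 1,3,5-tris(methoxymethoxy)benzene F2. n-BuLi in THF at 0 °C should lithiate F2 between two acetal oxygens to give 2,4,6-tris(methoxymethoxy)phenyllithium F3. F3 would be added at −78 °C to the N-methoxy-N-methyl amide F1 (made from 15 as above) to give (5Z,8Z,11Z,14Z,17R)-17-(tert-butyldimethylsilyloxy)-1-[2,4,6-tris(methoxymethoxy)phenyl]icosa-5,8,11,14-tetraen-1-one F4. Dilute HCl in MeOH at rt should then remove the three acetals and the silyl ether together. This comes back to the route at 22, bypassing 19 to 21.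

Step 9 (fourfold semihydrogenation). Uptake of hydrogen may overrun at one alkene or stop short at one alkyne, giving mixtures that are hard to separate from the tetraene, and the air-sensitive tetrayne may degrade on the catalyst. Fallback, setting out from 14: fourfold syn hydroboration with dicyclohexylborane (4.4 equiv, made from BH3·SMe2 and cyclohexene) in THF at 0 °C would give the tetrakis(dicyclohexylboryl) tetraene F5 (regioisomers at each alkyne, one drawn, all converging). Protonolysis of the four alkenyl C–B bonds with acetic acid at rt to 50 °C proceeds with retention and cannot over-reduce. The sequence comes back to the route at 15.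

**Further compounds**

F1 | step 11 | (5Z,8Z,11Z,14Z,17R)-17-(tert-butyldimethylsilyloxy)-N-methoxy-N-methylicosa-5,8,11,14-tetraenamide | CCC[C@@H](O[Si](C)(C)C(C)(C)C)C/C=C\C/C=C\C/C=C\C/C=C\CCCC(=O)N(C)OC
F2 | step 12 | 1,3,5-tris(methoxymethoxy)benzene | COCOc1cc(OCOC)cc(OCOC)c1
F3 | step 12 | 2,4,6-tris(methoxymethoxy)phenyllithium | [Li]c1c(OCOC)cc(OCOC)cc1OCOC
F4 | step 12 | (5Z,8Z,11Z,14Z,17R)-17-(tert-butyldimethylsilyloxy)-1-[2,4,6-tris(methoxymethoxy)phenyl]icosa-5,8,11,14-tetraen-1-one | CCC[C@@H](O[Si](C)(C)C(C)(C)C)C/C=C\C/C=C\C/C=C\C/C=C\CCCC(=O)c1c(OCOC)cc(OCOC)cc1OCOC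
F5 | step 9 | methyl (5Z,8Z,11Z,14Z,17R)-17-(tert-butyldimethylsilyloxy)-5,8,11,14-tetrakis(dicyclohexylboryl)icosa-5,8,11,14-tetraenoate (one regioisomer) | CCC[C@@H](O[Si](C)(C)C(C)(C)C)C/C=C(B(C1CCCCC1)C1CCCCC1)\C/C=C(B(C1CCCCC1)C1CCCCC1)\C/C=C(B(C1CCCCC1)C1CCCCC1)\C/C=C(B(C1CCCCC1)C1CCCCC1)\CCCC(=O)OC
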